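**Plan**

- Ring numbering: C1 (CMe=), C2 (=CH), C3 (CH on the quaternary carbon), C4 (CH–isopropenyl), C5, C6 (CH2). The retrosynthesis cuts, in order: the side-chain CH2–CH2 bond two carbons out from the quaternary carbon, the ring bond C1–C6, the C1=C2 double bond (olefination), and the bond from C3 to the quaternary carbon ([3,3] shift).
- Enabling feature: C1–C6 is the one ring bond that joins a vinylic carbon to a CH2 carrying no stereocenter. A (Z)-2-iodopropenyl group on C3 and a 2-iodoethyl group on C4 can therefore be joined by an sp2–sp3 coupling that leaves C3 and C4 untouched.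
- Forward: a δ-lactone serves as a temporary ring whose O1 stands, atom for atom, where C1 will be. The sequence is conjugate addition, ortho lactone, Johnson–Claisen with farnesol, lactol, ring opening by Stork–Zhao olefination, Appel iodination, ring closure, then side-chain extension.
- Stereochemistry: C4 is set by rhodium/(S)-BINAP catalysis. C3 and the quaternary carbon are relayed from C4 in the one Claisen event (ring-fixed ketene acetal, chair, attack anti to the C4 substituent, E-alkene of farnesol). The side-chain methyl center comes from (S)-Roche ester and the E-alkene from farnesol.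

Key step: step 7

Assumption: (S)-BINAP is taken to give (4S)-3, by analogy with the usual facial sense of rhodium/BINAP additions to six-membered enones and enoates; if the sense is opposite, (R)-BINAP is used.

**Route**

Step 1
Reactants: 1 5,6-dihydro-2H-pyran-2-one; 2 isopropenylboronic acid pinacol ester
Product: 3 (4S)-4-(prop-1-en-2-yl)oxan-2-one
Conditions: [Rh(OH)(cod)]2 (2.5 mol%), (S)-BINAP (5.5 mol%), dioxane/H2O 10:1, 50 °C
Reagents that add atoms: none
Why: Rhodium-catalyzed asymmetric conjugate addition of an alkenylboron reagent to an unsaturated lactone (Hayashi–Miyaura reaction); the BINAP-bound alkenylrhodium adds to one enantioface of the enoate and so sets C4.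

Step 2
Reactants: 3 (4S)-4-(prop-1-en-2-yl)oxan-2-one
Product: 5 (4S)-2,2-diethoxy-4-(prop-1-en-2-yl)oxane, via O-ethyl lactonium tetrafluoroborate 4 (not isolated)
Conditions: Et3OBF4, CH2Cl2, 25 °C; then NaOEt, EtOH, −78 to 0 °C
Reagents that add atoms: triethyloxonium tetrafluoroborate CC[O+](CC)CC.F[B-](F)(F)F; sodium ethoxide CC[O-].[Na+]
Why: O-alkylation of the lactone carbonyl with Meerwein salt and capture of the dialkoxycarbenium ion by ethoxide is the standard ortho lactone synthesis; the stereocenter and the isopropenyl group are not involved.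

Step 3
Reactants: 5 (4S)-2,2-diethoxy-4-(prop-1-en-2-yl)oxane; 6 (2E,6E)-farnesol
Product: 9 (3S,4S)-4-(prop-1-en-2-yl)-3-[(3R,6E)-3,7,11-trimethyldodeca-1,6,10-trien-3-yl]oxan-2-one, via mixed ethyl farnesyl ortho ester 7 (not isolated), via cyclic ketene acetal 8 (not isolated)
Conditions: 5 (1.5 equiv), EtCO2H (cat.), xylene, 140 °C, EtOH distilled off
Reagents that add atoms: none
Why: Johnson–Claisen (ortho ester Claisen) rearrangement through a lactone-derived ketene acetal: the ring fixes the ketene acetal geometry (C4 cis to the ring oxygen), the (2E)-alkene places the homogeranyl chain equatorial and the methyl axial in a chair transition state, and the allyl terminus is delivered anti to the C4 isopropenyl group, so C3 and the quaternary carbon are set together, trans to C4.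

Step 4
Reactants: 9 (3S,4S)-4-(prop-1-en-2-yl)-3-[(3R,6E)-3,7,11-trimethyldodeca-1,6,10-trien-3-yl]oxan-2-one
Product: 10 (3S,4S)-4-(prop-1-en-2-yl)-3-[(3R,6E)-3,7,11-trimethyldodeca-1,6,10-trien-3-yl]oxan-2-ol (lactol, both anomers)
Conditions: i-Bu2AlH (1.1 equiv), CH2Cl2, −78 °C; aqueous potassium sodium tartrate work-up
Reagents that add atoms: none
Why: Partial reduction of a δ-lactone to the lactol, the tetrahedral aluminate surviving at low temperature until work-up; the alkenes and the three stereocenters are untouched.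

Step 5
Reactants: 10 (3S,4S)-4-(prop-1-en-2-yl)-3-[(3R,6E)-3,7,11-trimethyldodeca-1,6,10-trien-3-yl]oxan-2-ol
Product: 11 (3S,4R,5R,8E)-5-ethenyl-4-[(1Z)-2-iodoprop-1-en-1-yl]-5,9,13-trimethyl-3-(prop-1-en-2-yl)tetradeca-8,12-dien-1-ol
Conditions: EtPPh3I, n-BuLi, THF, 0 °C; I2, −78 °C; NaN(SiMe3)2, −20 °C; then 10, −78 to 0 °C (3 equiv of ylide)
Reagents that add atoms: ethyltriphenylphosphonium iodide CC[P+](c1ccccc1)(c1ccccc1)c1ccccc1.[I-]; iodine II
Why: Stork–Zhao olefination of the open hydroxy-aldehyde form of the lactol with the α-iodo ylide should give the (Z)-2-iodoalkene (iodine cis to the chain) through the kinetically preferred cis-oxaphosphetane, and it frees the primary carbinol at the same time.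

Step 6
Reactants: 11 (3S,4R,5R,8E)-5-ethenyl-4-[(1Z)-2-iodoprop-1-en-1-yl]-5,9,13-trimethyl-3-(prop-1-en-2-yl)tetradeca-8,12-dien-1-ol
Product: 12 (3S,4R,5R,8E)-5-ethenyl-1-iodo-4-[(1Z)-2-iodoprop-1-en-1-yl]-5,9,13-trimethyl-3-(prop-1-en-2-yl)tetradeca-8,12-diene (chain numbered as in 11)
Conditions: I2, PPh3, imidazole, CH2Cl2, 0 °C
Reagents that add atoms: iodine II
Why: Appel iodination of the unhindered primary alcohol by SN2 displacement of the alkoxyphosphonium ion; the alkenyl iodide and the alkenes are inert under these neutral conditions.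

Step 7
Reactants: 12 (3S,4R,5R,8E)-5-ethenyl-1-iodo-4-[(1Z)-2-iodoprop-1-en-1-yl]-5,9,13-trimethyl-3-(prop-1-en-2-yl)tetradeca-8,12-diene
Product: 14 (3S,4S)-1-methyl-4-(prop-1-en-2-yl)-3-[(3R,6E)-3,7,11-trimethyldodeca-1,6,10-trien-3-yl]cyclohex-1-ene, via alkylzinc iodide 13 (not isolated)
Conditions: Zn dust (activated with BrCH2CH2Br and Me3SiCl), THF, 40 °C; then PdCl2(dppf) (5 mol%), THF, 0.01 M, 25 to 50 °C
Reagents that add atoms: none
Why: Activated zinc inserts only into the primary C(sp3)–I bond (alkenyl iodides are inert under these conditions) to give alkylzinc iodide 13; zerovalent palladium then adds oxidatively to the (Z)-alkenyl iodide, the tethered alkylzinc transmetalates, and reductive elimination from a seven-membered palladacycle forms the C6–C1 bond. The closest known reaction type is the Negishi alkyl–alkenyl cross-coupling, used here in its ring-closing form. The six-membered ring is closed by C(sp2)–C(sp3) reductive elimination with the alkene endocyclic, so no strained geometry is involved. No stereocenter is formed: C3 and C4 are carried in from step 3, and the coupling keeps the alkene geometry, which becomes the endocyclic C1=C2 bond. The step needs chemoselectivity between the two C–I bonds and coupling faster than β-hydride elimination or carbopalladation of the isopropenyl and vinyl groups; the Z geometry of 12 holds iodine cis to the chain so the termini can meet, the intramolecular transmetalation is fast, and the wide-bite-angle dppf ligand favours reductive elimination.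

Step 8
Reactants: 14 (3S,4S)-1-methyl-4-(prop-1-en-2-yl)-3-[(3R,6E)-3,7,11-trimethyldodeca-1,6,10-trien-3-yl]cyclohex-1-ene
Product: 16 (3S,4S)-3-[(3R,6E)-1-iodo-3,7,11-trimethyldodeca-6,10-dien-3-yl]-1-methyl-4-(prop-1-en-2-yl)cyclohex-1-ene, via alkylzirconocene chloride 15 (not isolated)
Conditions: Cp2Zr(H)Cl (1.2 equiv), THF, 25 °C; then I2, 0 °C
Reagents that add atoms: iodine II
Why: Hydrozirconation with Schwartz reagent followed by iodinolysis; the reagent adds to the monosubstituted vinyl group far faster than to the 1,1-disubstituted isopropenyl or the trisubstituted alkenes and places zirconium on the terminal carbon, and iodine then cleaves the C–Zr bond to the primary iodide.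

Step 9
Reactants: 17 methyl (2S)-3-hydroxy-2-methylpropanoate ((S)-Roche ester)
Product: 18 methyl (2S)-3-[(tert-butyldimethylsilyl)oxy]-2-methylpropanoate
Conditions: t-BuMe2SiCl, imidazole, CH2Cl2, 25 °C
Reagents that add atoms: tert-butyldimethylsilyl chloride CC(C)(C)[Si](C)(C)Cl
Why: Routine silylation of a primary alcohol; the stereocenter is not involved.

Step 10
Reactants: 18 methyl (2S)-3-[(tert-butyldimethylsilyl)oxy]-2-methylpropanoate
Product: 19 (2S)-3-[(tert-butyldimethylsilyl)oxy]-2-methylpropanal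
Conditions: i-Bu2AlH (1.05 equiv), CH2Cl2, −78 °C; aqueous potassium sodium tartrate work-up
Reagents that add atoms: none
Why: Low-temperature partial reduction of the ester to the aldehyde through the stable tetrahedral aluminate; the α-stereocenter is kept by working cold and using the aldehyde at once.

Step 11
Reactants: 19 (2S)-3-[(tert-butyldimethylsilyl)oxy]-2-methylpropanal
Product: 20 tert-butyldimethyl{[(2R)-2-methylbut-3-en-1-yl]oxy}silane
Conditions: Ph3PCH3Br, KN(SiMe3)2, THF, 0 °C; then 19, −78 to 0 °C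
Reagents that add atoms: methyltriphenylphosphonium bromide C[P+](c1ccccc1)(c1ccccc1)c1ccccc1.[Br-]
Why: Wittig methylenation of the aldehyde with the unstabilized ylide at low temperature, where α-epimerization should not compete (the descriptor changes only through the priority rules).

Step 12
Reactants: 20 tert-butyldimethyl{[(2R)-2-methylbut-3-en-1-yl]oxy}silane
Product: 21 (3R)-4-bromo-3-methylbut-1-ene
Conditions: Ph3PBr2, CH2Cl2, 25 °C; distillation
Reagents that add atoms: dibromotriphenylphosphorane BrP(Br)(c1ccccc1)(c1ccccc1)c1ccccc1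
Why: Direct conversion of a primary silyl ether into the bromide through the alkoxyphosphonium bromide (Appel-type SN2 at the primary carbon); the stereocenter and the terminal alkene are not involved.

Step 13
Reactants: 21 (3R)-4-bromo-3-methylbut-1-ene; 16 (3S,4S)-3-[(3R,6E)-1-iodo-3,7,11-trimethyldodeca-6,10-dien-3-yl]-1-methyl-4-(prop-1-en-2-yl)cyclohex-1-ene
Product: 23 (3S,4S)-1-methyl-4-(prop-1-en-2-yl)-3-[(3S,7S,10E)-3,7,11,15-tetramethylhexadeca-1,10,14-trien-7-yl]cyclohex-1-ene (CNP0208273.1), via Grignard reagent 22 (not isolated)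
Conditions: Mg turnings, THF, 0 to 25 °C; then 16, Li2CuCl4 (3 mol%), THF, −20 to 0 °C
Reagents that add atoms: none
Why: Copper-catalyzed sp3–sp3 coupling of a primary alkylmagnesium bromide with a primary alkyl iodide (Kochi coupling) joins the side chain without touching the alkenes; the methyl stereocenter of 22 is β to magnesium and not involved, and the reagent is used promptly and cold so that homoallyl–cyclopropylcarbinyl scrambling should not intervene.

**Compound list**

1 | 5,6-dihydro-2H-pyran-2-one | O=C1C=CCCO1 | starting material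
2 | isopropenylboronic acid pinacol ester (4,4,5,5-tetramethyl-2-(prop-1-en-2-yl)-1,3,2-dioxaborolane) | CC(=C)B1OC(C)(C)C(C)(C)O1 | starting material
3 | (4S)-4-(prop-1-en-2-yl)oxan-2-one | O=C1C[C@@H](C(=C)C)CCO1 | intermediate
4 | O-ethyl lactonium tetrafluoroborate of 3 ((4S)-6-ethoxy-4-(prop-1-en-2-yl)-2,3,4,5-tetrahydropyrylium tetrafluoroborate) | CCOC1=[O+]CC[C@H](C(=C)C)C1.F[B-](F)(F)F | intermediate
5 | (4S)-2,2-diethoxy-4-(prop-1-en-2-yl)oxane | CCOC1(OCC)C[C@@H](C(=C)C)CCO1 | intermediate
6 | (2E,6E)-farnesol ((2E,6E)-3,7,11-trimethyldodeca-2,6,10-trien-1-ol) | CC(C)=CCC/C(C)=C/CC/C(C)=C/CO | starting material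
7 | (4S)-2-ethoxy-4-(prop-1-en-2-yl)-2-{[(2E,6E)-3,7,11-trimethyldodeca-2,6,10-trien-1-yl]oxy}oxane (mixed ortho ester, both C2 epimers) | CCOC1(OC/C=C(\C)CC/C=C(\C)CCC=C(C)C)C[C@@H](C(=C)C)CCO1 | intermediate
8 | (4S)-4-(prop-1-en-2-yl)-6-{[(2E,6E)-3,7,11-trimethyldodeca-2,6,10-trien-1-yl]oxy}-3,4-dihydro-2H-pyran (cyclic ketene acetal) | C=C(C)[C@H]1CCOC(OC/C=C(\C)CC/C=C(\C)CCC=C(C)C)=C1 | intermediate
9 | (3S,4S)-4-(prop-1-en-2-yl)-3-[(3R,6E)-3,7,11-trimethyldodeca-1,6,10-trien-3-yl]oxan-2-one | C=C[C@@](C)(CC/C=C(\C)CCC=C(C)C)[C@H]1C(=O)OCC[C@@H]1C(=C)C | intermediate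
10 | (3S,4S)-4-(prop-1-en-2-yl)-3-[(3R,6E)-3,7,11-trimethyldodeca-1,6,10-trien-3-yl]oxan-2-ol (both anomers) | C=C[C@@](C)(CC/C=C(\C)CCC=C(C)C)[C@H]1C(O)OCC[C@@H]1C(=C)C | intermediate
11 | (3S,4R,5R,8E)-5-ethenyl-4-[(1Z)-2-iodoprop-1-en-1-yl]-5,9,13-trimethyl-3-(prop-1-en-2-yl)tetradeca-8,12-dien-1-ol | C=C[C@@](C)(CC/C=C(\C)CCC=C(C)C)[C@@H](/C=C(/C)I)[C@H](CCO)C(=C)C | intermediate
12 | (3S,4R,5R,8E)-5-ethenyl-1-iodo-4-[(1Z)-2-iodoprop-1-en-1-yl]-5,9,13-trimethyl-3-(prop-1-en-2-yl)tetradeca-8,12-diene (numbered as in 11) | C=C[C@@](C)(CC/C=C(\C)CCC=C(C)C)[C@@H](/C=C(/C)I)[C@H](CCI)C(=C)C | intermediate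
13 | alkylzinc iodide from 12 (zinc on the former CH2I carbon, alkenyl iodide intact) | C=C[C@@](C)(CC/C=C(\C)CCC=C(C)C)[C@@H](/C=C(/C)I)[C@H](CC[Zn]I)C(=C)C | intermediate
14 | (3S,4S)-1-methyl-4-(prop-1-en-2-yl)-3-[(3R,6E)-3,7,11-trimethyldodeca-1,6,10-trien-3-yl]cyclohex-1-ene | C=C[C@@](C)(CC/C=C(\C)CCC=C(C)C)[C@H]1C=C(C)CC[C@@H]1C(=C)C | intermediate
15 | alkylzirconocene chloride from 14 (Cp2ZrCl on the terminal carbon of the former vinyl group) | Cl[Zr](CC[C@@](C)(CC/C=C(\C)CCC=C(C)C)[C@H]1C=C(C)CC[C@@H]1C(=C)C)(C1C=CC=C1)C1C=CC=C1 | intermediate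
16 | (3S,4S)-3-[(3R,6E)-1-iodo-3,7,11-trimethyldodeca-6,10-dien-3-yl]-1-methyl-4-(prop-1-en-2-yl)cyclohex-1-ene | ICC[C@@](C)(CC/C=C(\C)CCC=C(C)C)[C@H]1C=C(C)CC[C@@H]1C(=C)C | intermediate
17 | methyl (2S)-3-hydroxy-2-methylpropanoate ((S)-Roche ester) | COC(=O)[C@@H](C)CO | starting material
18 | methyl (2S)-3-[(tert-butyldimethylsilyl)oxy]-2-methylpropanoate | COC(=O)[C@@H](C)CO[Si](C)(C)C(C)(C)C | intermediate
19 | (2S)-3-[(tert-butyldimethylsilyl)oxy]-2-methylpropanal | O=C[C@@H](C)CO[Si](C)(C)C(C)(C)C | intermediate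
20 | tert-butyldimethyl{[(2R)-2-methylbut-3-en-1-yl]oxy}silane | C=C[C@@H](C)CO[Si](C)(C)C(C)(C)C | intermediate
21 | (3R)-4-bromo-3-methylbut-1-ene | C=C[C@@H](C)CBr | intermediate
22 | [(2R)-2-methylbut-3-en-1-yl]magnesium bromide | C=C[C@@H](C)C[Mg]Br | intermediate
23 | (3S,4S)-1-methyl-4-(prop-1-en-2-yl)-3-[(3S,7S,10E)-3,7,11,15-tetramethylhexadeca-1,10,14-trien-7-yl]cyclohex-1-ene | C=C[C@@H](C)CCC[C@@](C)(CC/C=C(\C)CCC=C(C)C)[C@H]1C=C(C)CC[C@@H]1C(=C)C | target

**Step count and risks**

Total step count: 13. Longest linear sequence: 9 steps (steps 1–8 and 13, from 1); steps 9–12 make the side-chain fragment.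

Most likely to fail:

1. Step 7 (ring closure). The alkenylpalladium intermediate may undergo carbopalladation of the nearby isopropenyl or vinyl group, or the alkylpalladium may undergo β-hydride elimination, before reductive elimination. Zinc insertion may also be incomplete or accompanied by radical 5-exo cyclization onto the iodoalkene. Fallback (anionic cycloalkylation instead of palladium catalysis): from 11, chlorination (PPh3, N-chlorosuccinimide, CH2Cl2, 0 °C) would give the primary chloride (3S,4R,5R,8E)-1-chloro-5-ethenyl-4-[(1Z)-2-iodoprop-1-en-1-yl]-5,9,13-trimethyl-3-(prop-1-en-2-yl)tetradeca-8,12-diene F1. Iodine–lithium exchange with t-BuLi (2.1 equiv, Et2O, −78 °C), much faster at the alkenyl iodide than any reaction of the alkyl chloride, would give the alkenyllithium with retained geometry F2. Warming in THF/HMPA should close the ring by intramolecular SN2 alkylation and return to the route at 14.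

2. Step 3 (ortho lactone Claisen). The mixed ortho ester may lose the ring oxygen instead of ethanol, so that rearrangement runs through an acyclic ketene acetal without ring control; a boat transition state would erode the configuration at the quaternary carbon; farnesol may dehydrate under hot acid. Fallback (reagent-controlled ester enolate Claisen on an acyclic ester): from 3, saponification (LiOH, THF/H2O), silylation (t-BuMe2SiCl, imidazole, DMF) and cleavage of the silyl ester (K2CO3, MeOH/H2O) would give (3S)-5-[(tert-butyldimethylsilyl)oxy]-3-(prop-1-en-2-yl)pentanoic acid F3. Esterification with 6 (EDC·HCl, DMAP, CH2Cl2) would give the farnesyl ester F4. Treatment with (4S,5S)-2-bromo-4,5-diphenyl-1,3-bis{[3,5-bis(trifluoromethyl)phenyl]sulfonyl}-1,3,2-diazaborolidine and i-Pr2NEt (CH2Cl2, −78 to 25 °C; the antipodal reagent if the pairing proves mismatched) would give the O-boron ketene acetal with the alkyl group cis to O–B F5. This should undergo the Ireland–Claisen rearrangement through a chair to the acid (2S,3S)-5-[(tert-butyldimethylsilyl)oxy]-3-(prop-1-en-2-yl)-2-[(3R,6E)-3,7,11-trimethyldodeca-1,6,10-trien-3-yl]pentanoic acid F6. Desilylation with aqueous HF in MeCN and spontaneous lactonization return to the route at 9.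

3. Step 5 (olefination of the lactol). The open aldehyde form of this hindered lactol may be too scarce and too crowded for the bulky α-iodo ylide, giving slow conversion, epimerization at the α-carbon by excess base, or loss of Z selectivity. Fallback (olefination of a free, protected aldehyde): from 9, full reduction (LiAlH4, THF, 0 °C) would give the diol (2S,3S)-3-(prop-1-en-2-yl)-2-[(3R,6E)-3,7,11-trimethyldodeca-1,6,10-trien-3-yl]pentane-1,5-diol F7. Selective silylation of the less hindered C5 hydroxyl (t-BuMe2SiCl 1.05 equiv, imidazole, CH2Cl2, −20 °C) would give the mono-silyl ether (2S,3S)-5-[(tert-butyldimethylsilyl)oxy]-3-(prop-1-en-2-yl)-2-[(3R,6E)-3,7,11-trimethyldodeca-1,6,10-trien-3-yl]pentan-1-ol F8. Dess–Martin oxidation (NaHCO3, CH2Cl2) would give the aldehyde (2S,3S)-5-[(tert-butyldimethylsilyl)oxy]-3-(prop-1-en-2-yl)-2-[(3R,6E)-3,7,11-trimethyldodeca-1,6,10-trien-3-yl]pentanal F9. Stork–Zhao olefination as in step 5 would give the silyl ether of 11 F10, and Bu4NF in THF returns to the route at 11.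

Further compounds

F1 | step 7 | (3S,4R,5R,8E)-1-chloro-5-ethenyl-4-[(1Z)-2-iodoprop-1-en-1-yl]-5,9,13-trimethyl-3-(prop-1-en-2-yl)tetradeca-8,12-diene (numbered as in 11) | C=C[C@@](C)(CC/C=C(\C)CCC=C(C)C)[C@@H](/C=C(/C)I)[C@H](CCCl)C(=C)C
F2 | step 7 | alkenyllithium from F1 (lithium in place of iodine, geometry retained) | C=C[C@@](C)(CC/C=C(\C)CCC=C(C)C)[C@@H](/C=C(/C)[Li])[C@H](CCCl)C(=C)C
F3 | step 3 | (3S)-5-[(tert-butyldimethylsilyl)oxy]-3-(prop-1-en-2-yl)pentanoic acid | OC(=O)C[C@@H](C(=C)C)CCO[Si](C)(C)C(C)(C)C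
F4 | step 3 | (2E,6E)-3,7,11-trimethyldodeca-2,6,10-trien-1-yl (3S)-5-[(tert-butyldimethylsilyl)oxy]-3-(prop-1-en-2-yl)pentanoate | CC(C)=CCC/C(C)=C/CC/C(C)=C/COC(=O)C[C@@H](C(=C)C)CCO[Si](C)(C)C(C)(C)C
F5 | step 3 | O-boron ketene acetal of F4 with the (4S,5S)-4,5-diphenyl-1,3-bis{[3,5-bis(trifluoromethyl)phenyl]sulfonyl}-1,3,2-diazaborolidin-2-yl group on oxygen, alkyl group cis to O–B | CC(C)=CCC/C(C)=C/CC/C(C)=C/CO/C(OB1N(S(=O)(=O)c2cc(cc(c2)C(F)(F)F)C(F)(F)F)[C@@H](c2ccccc2)[C@H](c2ccccc2)N1S(=O)(=O)c1cc(cc(c1)C(F)(F)F)C(F)(F)F)=C/[C@@H](C(=C)C)CCO[Si](C)(C)C(C)(C)C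
F6 | step 3 | (2S,3S)-5-[(tert-butyldimethylsilyl)oxy]-3-(prop-1-en-2-yl)-2-[(3R,6E)-3,7,11-trimethyldodeca-1,6,10-trien-3-yl]pentanoic acid | C=C[C@@](C)(CC/C=C(\C)CCC=C(C)C)[C@@H](C(=O)O)[C@H](CCO[Si](C)(C)C(C)(C)C)C(=C)C
F7 | step 5 | (2S,3S)-3-(prop-1-en-2-yl)-2-[(3R,6E)-3,7,11-trimethyldodeca-1,6,10-trien-3-yl]pentane-1,5-diol | C=C[C@@](C)(CC/C=C(\C)CCC=C(C)C)[C@@H](CO)[C@H](CCO)C(=C)C
F8 | step 5 | (2S,3S)-5-[(tert-butyldimethylsilyl)oxy]-3-(prop-1-en-2-yl)-2-[(3R,6E)-3,7,11-trimethyldodeca-1,6,10-trien-3-yl]pentan-1-ol | C=C[C@@](C)(CC/C=C(\C)CCC=C(C)C)[C@@H](CO)[C@H](CCO[Si](C)(C)C(C)(C)C)C(=C)C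
F9 | step 5 | (2S,3S)-5-[(tert-butyldimethylsilyl)oxy]-3-(prop-1-en-2-yl)-2-[(3R,6E)-3,7,11-trimethyldodeca-1,6,10-trien-3-yl]pentanal | C=C[C@@](C)(CC/C=C(\C)CCC=C(C)C)[C@@H](C=O)[C@H](CCO[Si](C)(C)C(C)(C)C)C(=C)C
F10 | step 5 | tert-butyldimethylsilyl ether of 11 | C=C[C@@](C)(CC/C=C(\C)CCC=C(C)C)[C@@H](/C=C(/C)I)[C@H](CCO[Si](C)(C)C(C)(C)C)C(=C)C
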